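**Retrosynthetic overview**
- Labels: ring B is the central benzene, with C1 (O–ring A), C2 (H), C3 (OH), C4 (O–ring C), C5 (OH) and C6 (O–ring D). Ring A is 2,4,6-trihydroxyphenyl. Rings C and D are both 3,4,5-trihydroxyphenyl.
- Feature used: the oxygens at C1/C3/C5 of ring B form a phloroglucinol (triketide) pattern. C4 and C6 are its "methylene" carbons, and each carries an aryloxy group. Because C and D are identical, C4–C5–C6 is a symmetric ketone.
- Key disconnection: ring B itself is cut at C6–C1 and C3–C4. This gives 1,3-bis(aryloxy)acetone (C4–C5–C6) and a methyl 3-aryloxypropiolate (C1–C2–C3), which are joined by a [3+3] Michael–Dieckmann benzannulation. The three crowded Ar–O–Ar links are therefore laid down earlier as easy O–C(sp3) and O–C(sp) bonds, and none is made by arylation.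
- Ring order: A, C and D are bought as trimethoxyphenols. Ring B is the only ring formed (step 4), and its six carbons come from 1,3-dichloroacetone, trichloroethylene and methyl chloroformate.
- Last step: ninefold O-demethylation.

Key step: step 4

Remark: the target has no stereocentre and its diaryl ether axes rotate freely. It is therefore achiral, the "single enantiomer" is the compound itself, and no step needs stereocontrol. Compounds 1, 2, 5, 6 and 9 are taken as catalogue chemicals.

Step 1
Reactants: 1 3,4,5-trimethoxyphenol (2 equiv); 2 1,3-dichloroacetone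
Product: 4 1,3-bis(3,4,5-trimethoxyphenoxy)propan-2-one, via 1-chloro-3-(3,4,5-trimethoxyphenoxy)propan-2-one 3 (not isolated)
Conditions: K2CO3 (2.5 equiv), acetone, reflux, N2
Reagents that add atoms: none
Why: Double Williamson ether synthesis, in which the α-chloroketone carbons of 2 are very reactive SN2 centres and the phenoxide of 1 is unhindered, so both chlorides should be displaced under mild carbonate conditions without forming a stereocentre.

Step 2
Reactants: 5 2,4,6-trimethoxyphenol; 6 trichloroethylene
Product: 8 2-{[(E)-1,2-dichloroethenyl]oxy}-1,3,5-trimethoxybenzene, via dichloroacetylene 7 (not isolated)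
Conditions: K2CO3, DMF, 70 °C, N2 (closed, well-vented set-up; 7 is kept at low stationary concentration)
Reagents that add atoms: none
Why: Known synthesis of aryl 1,2-dichlorovinyl ethers: base-induced loss of HCl from 6 gives 7, to which the phenoxide adds in anti fashion to give the E alkene (erased in step 3), and the linear electrophile does not feel the two ortho-methoxy groups of 5.

Step 3
Reactants: 8 2-{[(E)-1,2-dichloroethenyl]oxy}-1,3,5-trimethoxybenzene; 9 methyl chloroformate
Product: 12 methyl 3-(2,4,6-trimethoxyphenoxy)prop-2-ynoate, via 2-[(chloroethynyl)oxy]-1,3,5-trimethoxybenzene 10 (not isolated), via lithium (2,4,6-trimethoxyphenoxy)acetylide 11 (not isolated)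
Conditions: n-BuLi (2.2 equiv), THF, −78 to −40 °C; cannulation into 9 (excess), −78 to 0 °C; chromatography on Et3N-deactivated silica
Reagents that add atoms: none
Why: Known dichlorovinyl ether to ynol ether sequence: n-BuLi removes the vinyl proton with loss of LiCl to give 10, a second equivalent gives acetylide 11 by Cl/Li exchange, and C-acylation with the chloroformate gives the push–pull ynoate 12, while ring lithiation between the methoxy groups should not compete at −78 °C.

Step 4
Reactants: 4 1,3-bis(3,4,5-trimethoxyphenoxy)propan-2-one; 12 methyl 3-(2,4,6-trimethoxyphenoxy)prop-2-ynoate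
Product: 15 2,4-bis(3,4,5-trimethoxyphenoxy)-5-(2,4,6-trimethoxyphenoxy)benzene-1,3-diol, via methyl 5-oxo-3-(2,4,6-trimethoxyphenoxy)-4,6-bis(3,4,5-trimethoxyphenoxy)hex-2-enoate 13 (not isolated), via 5-(2,4,6-trimethoxyphenoxy)-2,6-bis(3,4,5-trimethoxyphenoxy)cyclohex-4-ene-1,3-dione 14 (not isolated)
Conditions: 4, LiHMDS (1.0 equiv), THF, −78 °C; 12, −78 to −20 °C; LDA (2.1 equiv), −78 °C to rt; 1 M HCl, N2
Reagents that add atoms: none
Why: Proposed new method: the lithium enolate of 4 should attack the oxygen-bearing alkyne carbon of 12, the one site where ynoate (β-carbon) and ynol ether (α-carbon) polarisation agree, which forms C6–C1 and after proton shift leaves the delocalised anion of 13; LDA then deprotonates the remaining ArOCH2 group, and this terminal, most nucleophilic carbon of the dianion attacks the ester (Dieckmann condensation), which forms C3–C4, expels methoxide and gives 14, whose double enolisation to the resorcinolate of 15 is irreversible. The closest known reaction types are the Michael addition–Dieckmann benzannulation of acetonedicarboxylate or dibenzyl ketone anions with 2-alkynoates to resorcinols and the terminal C-acylation of 1,3-dicarbonyl dianions; what has not been shown is an α,α'-bis(aryloxy) ketone as the 1,3-dinucleophile together with a 3-aryloxypropiolate as the C3 unit. Ring B closes in a favoured 6-(enolendo)-exo-trig mode at the ester carbonyl, and the E/Z isomers of 13 can interconvert through the dienolate so that ester and carbanion come to the same side. No stereocentre has to be controlled, because the sp3 centres of 13 and 14 and the alkene geometry all vanish on aromatisation. Regioselectivity comes from the substrate: rings C and D are the same, so the two α-carbons of 4 are equivalent and either orientation of 12 gives the same arene, with C2–H arising from the ester-side alkyne carbon. The step needs C- over O-acylation and retention of the ring A aryloxy group: closure through the enolate oxygen gives a 2-pyranone that the liberated methoxide can re-open while aromatisation drains the equilibrium (behaviour known for 6-benzyl-2-pyranones), and 13 is kept as an anion with no added alkoxide so that addition–elimination at C1 is disfavoured.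

Step 5
Reactants: 15 2,4-bis(3,4,5-trimethoxyphenoxy)-5-(2,4,6-trimethoxyphenoxy)benzene-1,3-diol
Product: 16 2,4-bis(3,4,5-trihydroxyphenoxy)-5-(2,4,6-trihydroxyphenoxy)benzene-1,3-diol (target)
Conditions: BBr3 (15 equiv), CH2Cl2, −78 °C to rt, Ar; ice-water quench; EtOAc extraction; Sephadex LH-20 with degassed solvents
Reagents that add atoms: none
Why: Lewis-acid aryl methyl ether cleavage, in which bromide attacks only the nine methyl carbons, the three diaryl ether links offer no sp3 carbon and should survive, and exclusion of air with a cold aqueous (not methanolic) quench protects the pyrogallol rings and the phloroglucinol-type ethers.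

**Compound list**
1 | 3,4,5-trimethoxyphenol | COc1cc(O)cc(OC)c1OC | starting material
2 | 1,3-dichloroacetone | ClCC(=O)CCl | starting material
3 | 1-chloro-3-(3,4,5-trimethoxyphenoxy)propan-2-one | COc1cc(OCC(=O)CCl)cc(OC)c1OC | intermediate
4 | 1,3-bis(3,4,5-trimethoxyphenoxy)propan-2-one | COc1cc(OCC(=O)COc2cc(OC)c(OC)c(OC)c2)cc(OC)c1OC | intermediate
5 | 2,4,6-trimethoxyphenol | COc1cc(OC)c(O)c(OC)c1 | starting material
6 | trichloroethylene | ClC=C(Cl)Cl | starting material
7 | dichloroacetylene | ClC#CCl | intermediate
8 | 2-{[(E)-1,2-dichloroethenyl]oxy}-1,3,5-trimethoxybenzene | COc1cc(OC)c(O/C(Cl)=C\Cl)c(OC)c1 | intermediate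
9 | methyl chloroformate | COC(=O)Cl | starting material
10 | 2-[(chloroethynyl)oxy]-1,3,5-trimethoxybenzene | COc1cc(OC)c(OC#CCl)c(OC)c1 | intermediate
11 | lithium (2,4,6-trimethoxyphenoxy)acetylide | COc1cc(OC)c(OC#C[Li])c(OC)c1 | intermediate
12 | methyl 3-(2,4,6-trimethoxyphenoxy)prop-2-ynoate | COC(=O)C#COc1c(OC)cc(OC)cc1OC | intermediate
13 | methyl 5-oxo-3-(2,4,6-trimethoxyphenoxy)-4,6-bis(3,4,5-trimethoxyphenoxy)hex-2-enoate (neutral form of the lithium salts; racemic, equilibrating E/Z mixture) | COC(=O)C=C(Oc1c(OC)cc(OC)cc1OC)C(Oc1cc(OC)c(OC)c(OC)c1)C(=O)COc1cc(OC)c(OC)c(OC)c1 | intermediate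
14 | 5-(2,4,6-trimethoxyphenoxy)-2,6-bis(3,4,5-trimethoxyphenoxy)cyclohex-4-ene-1,3-dione (keto tautomer of 15; configuration undefined) | O=C1C=C(Oc2c(OC)cc(OC)cc2OC)C(Oc2cc(OC)c(OC)c(OC)c2)C(=O)C1Oc1cc(OC)c(OC)c(OC)c1 | intermediate
15 | 2,4-bis(3,4,5-trimethoxyphenoxy)-5-(2,4,6-trimethoxyphenoxy)benzene-1,3-diol | COc1cc(OC)c(Oc2cc(O)c(Oc3cc(OC)c(OC)c(OC)c3)c(O)c2Oc2cc(OC)c(OC)c(OC)c2)c(OC)c1 | intermediate
16 | 2,4-bis(3,4,5-trihydroxyphenoxy)-5-(2,4,6-trihydroxyphenoxy)benzene-1,3-diol (CNP0304743.0, achiral) | Oc1cc(O)c(Oc2cc(O)c(Oc3cc(O)c(O)c(O)c3)c(O)c2Oc2cc(O)c(O)c(O)c2)c(O)c1 | target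

Total step count: 5. Longest linear sequence: 4 steps (5 → 8 → 12 → 15 → 16).

**Steps most likely to fail**

**Step 4.**
- What may go wrong: attack of the enolate at the ester carbonyl or through oxygen instead of at the alkyne carbon; closure through oxygen to pyranones that do not re-open; expulsion of the ring A aryloxide by addition–elimination; self-aldol reaction of the ketone.
- Fallback: known chemistry, with ring B bought rather than built. It sets out from 5 and 1 and returns at 15.
- Cu-catalysed Ullmann coupling (CuI, picolinic acid, K3PO4, DMSO, 90 °C) of 5 with commercial 1-bromo-2,4-difluoro-5-iodobenzene at the C–I bond should give 2-(5-bromo-2,4-difluorophenoxy)-1,3,5-trimethoxybenzene F1.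
- Br/Mg exchange (i-PrMgCl·LiCl) and DMF follow. On the resulting hemiaminal alkoxide in the same flask, LDA deprotonation between the two fluorines and DMF again should give 2,4-difluoro-5-(2,4,6-trimethoxyphenoxy)benzene-1,3-dicarbaldehyde F2.
- Both C–F bonds are ortho or para to both formyl groups. Two equivalents of 1 (K2CO3, DMF) should therefore give, by double SNAr, 2,4-bis(3,4,5-trimethoxyphenoxy)-5-(2,4,6-trimethoxyphenoxy)benzene-1,3-dicarbaldehyde F3.
- Double Baeyer–Villiger oxidation (mCPBA, NaHCO3, CH2Cl2) should give 2,4-bis(3,4,5-trimethoxyphenoxy)-5-(2,4,6-trimethoxyphenoxy)-1,3-phenylene diformate F4. Methanolysis (K2CO3, MeOH) then gives 15.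

**Step 3.**
- What may go wrong: hydration or oligomerisation of the push–pull alkyne during isolation; competing ring lithiation; a second addition of the acetylide to the new ester.
- Fallback: an sp2 surrogate of the same oxidation level replaces the alkyne. It sets out from 5 and returns at 13.
- Vinylic substitution (addition–elimination) of the potassium salt of 5 on commercial methyl 3,3-dichloroacrylate (K2CO3, DMF, rt) should give methyl 3-chloro-3-(2,4,6-trimethoxyphenoxy)prop-2-enoate F5, which tolerates chromatography.
- The lithium enolate of 4 adds to its β-carbon and chloride leaves. This gives 13 directly, and the route continues with the LDA stage of step 4.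

**Step 5.**
- What may go wrong: incomplete cleavage across nine sites; air oxidation of the pyrogallol rings during isolation; acid-promoted exchange at the phloroglucinol-type ethers.
- Fallback: capture, purify and release instead of direct isolation. It sets out from 15 and returns at 16.
- The crude BBr3 product is acetylated at once (Ac2O, pyridine, Ar). This gives the air-stable 2,4-bis(3,4,5-triacetoxyphenoxy)-5-(2,4,6-triacetoxyphenoxy)-1,3-phenylene diacetate F6, which can be purified on silica and separated from partly methylated material.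
- Hydrazinolysis (N2H4·H2O, degassed MeCN, 0 °C to rt) under reducing, nearly neutral conditions then frees 16.

**Further compounds**
F1 | step 4 | 2-(5-bromo-2,4-difluorophenoxy)-1,3,5-trimethoxybenzene | COc1cc(OC)c(Oc2cc(Br)c(F)cc2F)c(OC)c1
F2 | step 4 | 2,4-difluoro-5-(2,4,6-trimethoxyphenoxy)benzene-1,3-dicarbaldehyde | COc1cc(OC)c(Oc2cc(C=O)c(F)c(C=O)c2F)c(OC)c1
F3 | step 4 | 2,4-bis(3,4,5-trimethoxyphenoxy)-5-(2,4,6-trimethoxyphenoxy)benzene-1,3-dicarbaldehyde | COc1cc(OC)c(Oc2cc(C=O)c(Oc3cc(OC)c(OC)c(OC)c3)c(C=O)c2Oc2cc(OC)c(OC)c(OC)c2)c(OC)c1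
F4 | step 4 | 2,4-bis(3,4,5-trimethoxyphenoxy)-5-(2,4,6-trimethoxyphenoxy)-1,3-phenylene diformate | COc1cc(OC)c(Oc2cc(OC=O)c(Oc3cc(OC)c(OC)c(OC)c3)c(OC=O)c2Oc2cc(OC)c(OC)c(OC)c2)c(OC)c1
F5 | step 3 | methyl 3-chloro-3-(2,4,6-trimethoxyphenoxy)prop-2-enoate (E/Z undefined) | COC(=O)C=C(Cl)Oc1c(OC)cc(OC)cc1OC
F6 | step 5 | 2,4-bis(3,4,5-triacetoxyphenoxy)-5-(2,4,6-triacetoxyphenoxy)-1,3-phenylene diacetate | CC(=O)Oc1cc(OC(C)=O)c(Oc2cc(OC(C)=O)c(Oc3cc(OC(C)=O)c(OC(C)=O)c(OC(C)=O)c3)c(OC(C)=O)c2Oc2cc(OC(C)=O)c(OC(C)=O)c(OC(C)=O)c2)c(OC(C)=O)c1
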